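## The problem

Locants follow the spiro[5.5]undecane skeleton of the target: C1–C5 and the spiro carbon C6 form ring A, C6–C11 form ring B, and C14 is the methylidene carbon on C1.

- The target 27 joins two cyclohexanes at a quaternary spiro carbon (C6) that sits between a second quaternary carbon (C5, gem-dimethyl) and the sp2 carbon C1. The C5–C6 bond is therefore the hardest skeletal bond.
- Ring A carries an allylic carbinol (C2, R) and, 1,3-trans to it, a secondary bromide at the neopentyl position C4 (R).
- Ring B carries a secondary bromide (C8, S) next to a tertiary chloride (C9, S, with a methyl group). The two halogens are trans, and the bromine is cis to C5.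
- C6 is a stereocentre only because the two arms of ring B differ. Its configuration is fixed at the moment one arm is functionalised, so ring A has to be complete and chiral before ring B is touched. C2 can control C4 (1,3 across C3), but ring-B centres can only be set by reagent control and by the chair preference of ring B (C5 equatorial, C1 axial).
- Sensitive groups: the tertiary chloride and both secondary bromides (elimination under base), the allylic alcohol beside the exocyclic alkene (ionisation, allylic transposition, electrophiles), and any β-hydroxy ketone on the way (retro-aldol, dehydration).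
- The enabling feature: C2 is a carbinol two carbons from C4, the later bromide site. If C4 is a ketone, the C2–C3 bond is an aldol bond between a methyl ketone on C5 (C3/C4) and an α-methylene aldehyde on C6 (C1/C2/C14). With ring B held as a symmetric ketal, that keto aldehyde is achiral, and C2 becomes the first stereocentre.

## Retrosynthesis

**Ring-B halogens.** Target 27 comes from silyl ether 26. The C9–Cl bond of 26 is cut to tertiary alcohol 25, and the C9 methyl is cut to α-bromo ketone 24. Direct bromochlorination of a C8=C9 alkene is shorter, but on this locked ring anti addition is expected to favour the diaxial array, whereas 27 has both halogens equatorial. The stepwise order sets C8 under ketone control (equatorial bromide), then C9 by axial methyl delivery, then replaces OH by Cl on the same face. The forward steps need a non-basic methyl donor and a neutral chlorination.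

**C8–Br and C6.** Bromo ketone 24 comes from silyl enol ether 23, and 23 from the symmetric ring-B ketone 22. Cutting here turns the C6 problem into a choice between two diastereotopic α-methylene groups, which a chiral lithium amide can make. Ketone 22 has only the two ring-A stereocentres. It comes from ketal 21 by hydrolysis.

**C4–Br.** Bromide 21 is cut to the cis carbinol 20 (substitution with inversion), which comes from ketone 19 and then from hydroxy ketone 18. Using the C4 ketone of the aldol product as the bromide precursor avoids any separate oxidation at C4. The cost is a substitution at a neopentyl carbon, which is the weakest step after the key step. A catalyst-controlled reduction is required because the cis carbinol is needed for inversion.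

**C2–C3 (key cut).** Hydroxy ketone 18 is opened to the achiral keto enal 16. This cut removes ring A and the only stereocentre in one stroke. A cut at C1–C6 or C5–C6 would have to form a quaternary centre in the ring closure. The forward reaction must be an enantioselective intramolecular aldol that adds 1,2 to an α-methylene aldehyde.

**Ketone and methylidene.** Keto enal 16 comes from enal 15 by Markovnikov oxidation of the vinyl group, and 15 from aldehyde 13 by α-methylenation. The vinyl group is a masked methyl ketone that survives hydride, ylide and base. The methylidene is installed only when the aldehyde is in place.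

**C1–C2.** Aldehyde 13 comes from enol ether 11 by hydrolysis, and 11 from neopentyl aldehyde 8 and phosphonium salt 9. This one-carbon homologation is preferred to a two-carbon nucleophile because the carbon on C6 is already at the correct oxidation level in 8.

**C5–C6.** Aldehyde 8 comes from alcohol 7 and acid 6. The bond between the two quaternary carbons of 6 is cut by an Ireland–Claisen disconnection to prenyl ester 3, made from acid 1 and prenol 2. A sigmatropic shift is the most reliable way to join two fully substituted carbons. The precursor is an achiral ester of two commercial compounds.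

## Roads not taken

**Alternative 1:** Gold-catalysed dearomative ipso-cyclisation.
- Cut: C1–C6.
- Forward step: a cationic monovalent gold catalyst (Ph3PAuNTf2) activates the terminal alkyne of phenol A1. The para carbon attacks the internal alkyne carbon (6-exo-dig) and gives spirodienone A2, with ring A, the methylidene and the spiro centre formed together.
- Merits: convergent; one catalytic step builds the spiro centre; ring B arrives as a symmetric dienone with a carbonyl at C9 and functional handles on both arms.
- Weak points: C2 and C4 must both be set on the open chain before cyclisation (two asymmetric operations instead of one). The ipso attack has to form C6 next to the quaternary C5 with two bulky silyloxy groups in the tether. Both enone alkenes must then be reduced without touching the methylidene. The C4 bromide still requires the same neopentyl substitution, and ring B still needs desymmetrisation.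
- Comparison: the gold route is more convergent and delivers ring-B oxidation for free. The chosen plan sets against it a sigmatropic construction of the C5–C6 bond and a single catalytic stereo-defining step on an achiral substrate.

**Alternative 2:** Haloperoxidase bromonium spirocyclisation.
- Cut: C4–Br and C5–C6 together.
- Forward step: a vanadium-dependent bromoperoxidase (vanadate, H2O2, KBr) brominates the terminal alkene of (E)-γ-bisabolene A3. The tetrasubstituted alkene closes ring A and gives A4 after proton loss.
- Merits: by far the shortest entry. It installs the neopentyl C4 bromide in the ring-forming step, exactly the bond that costs the chosen plan its riskiest substitution.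
- Weak points: the isolated enzyme releases a diffusible electrophilic bromine species, so site selectivity among three alkenes, conversion to spirocycle and enantioselectivity are all poor. A4 lacks the C2 oxygen, so a late allylic oxidation with no stereocontrol element would be needed. The C8=C9 alkene of A4 must then take up Br and Cl, where anti addition on the locked ring favours the diaxial isomer.
- Comparison: this road is clearly better in step count and in forming C4–Br. The chosen plan sets against it predictable absolute control at every centre and a ring-B sequence designed for the diequatorial halide pattern.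

**Alternative 3:** Robinson spiroannulation.
- Cut: C6–C11 and C7–C8 (ring B).
- Forward step: formyl ketone A5 adds through C6 to methyl vinyl ketone A6. Aldol condensation onto the formyl carbon gives spiro enedione A7.
- Merits: classical and scalable. The enone differentiates the two arms of ring B from the start, so no chiral-base desymmetrisation is needed. The C4 bromide is made on a simple monocyclic ketone.
- Weak points: the Michael addition must create C6 next to the quaternary C5. Facial control by the remote C4 bromide is uncertain. The bromide and the formyl group must survive base. The C1 ketone then needs α-oxygenation at C2 with stereocontrol and methylenation of a carbonyl flanked by the spiro centre. Absolute configuration rests on an enantiopure A5, again a neopentyl bromide.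
- Comparison: this road is stronger for ring-B differentiation. The chosen plan delivers the C1 methylidene and C2 oxygen directly from the ring-closing step and fixes absolute configuration catalytically.

Key step: step 9

Assumptions:
- Acid 1 is taken as purchasable; otherwise it is one saponification (LiOH) from its commercial ethyl ester.
- The L-amino-acid catalyst of step 9 is taken to follow the usual hydrogen-bonded enamine sense (Re-face attack, giving 2R); if the sense is reversed on this substrate, the D-enantiomer is used.
- The (R,R)-lithium amide of step 14 is taken to remove the axial hydrogen of the arm that becomes C7–C8, by analogy with 4-substituted cyclohexanones; if the sense is reversed, the (S,S)-amide is used.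

## Steps

Step 1
Reactants: 1 1,4-dioxaspiro[4.5]decane-8-carboxylic acid; 2 3-methylbut-2-en-1-ol (prenol)
Product: 3 3-methylbut-2-en-1-yl 1,4-dioxaspiro[4.5]decane-8-carboxylate
Conditions: EDC·HCl, DMAP (cat.), CH2Cl2, 0 °C → rt
Reagents that add atoms: none
Why: Steglich-type carbodiimide esterification of an unhindered acid with a primary allylic alcohol; the neutral conditions leave the ketal and the prenyl alkene untouched.

Step 2
Reactants: 3 3-methylbut-2-en-1-yl 1,4-dioxaspiro[4.5]decane-8-carboxylate
Product: 6 8-(2-methylbut-3-en-2-yl)-1,4-dioxaspiro[4.5]decane-8-carboxylic acid, via silyl ketene acetal 4 (not isolated), via trimethylsilyl ester 5 (not isolated)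
Conditions: LiN(iPr)2, THF, −78 °C; Me3SiCl, Et3N, −78 → 65 °C; aq. NH4Cl work-up
Reagents that add atoms: chlorotrimethylsilane, C[Si](C)(C)Cl (retained only in 4 and 5)
Why: Ireland–Claisen rearrangement; the ketene acetal has a ring carbon as its α-carbon, so there is no enolate geometry issue, and the [3,3] shift joins that carbon to the dimethyl-substituted allyl terminus, forming the C5–C6 bond and both quaternary carbons without creating a stereocentre.

Step 3
Reactants: 6 8-(2-methylbut-3-en-2-yl)-1,4-dioxaspiro[4.5]decane-8-carboxylic acid
Product: 7 [8-(2-methylbut-3-en-2-yl)-1,4-dioxaspiro[4.5]decan-8-yl]methanol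
Conditions: LiAlH4, THF, 0 → 65 °C
Reagents that add atoms: none
Why: Hydride reduction of a hindered carboxylic acid to the neopentyl alcohol; ketal and isolated alkene are inert to LiAlH4.

Step 4
Reactants: 7 [8-(2-methylbut-3-en-2-yl)-1,4-dioxaspiro[4.5]decan-8-yl]methanol
Product: 8 8-(2-methylbut-3-en-2-yl)-1,4-dioxaspiro[4.5]decane-8-carbaldehyde
Conditions: tetrapropylammonium perruthenate (nPr4N)RuO4 (5 mol %), N-methylmorpholine N-oxide, 4 Å sieves, CH2Cl2, rt
Reagents that add atoms: none
Why: Ley–Griffith oxidation under neutral conditions; the aldehyde has no α-hydrogen, so neither over-oxidation through an enol nor ketal loss is expected.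

Step 5
Reactants: 8 8-(2-methylbut-3-en-2-yl)-1,4-dioxaspiro[4.5]decane-8-carbaldehyde; 9 (methoxymethyl)triphenylphosphonium chloride
Product: 11 8-(2-methoxyethenyl)-8-(2-methylbut-3-en-2-yl)-1,4-dioxaspiro[4.5]decane (E/Z mixture), via phosphorus ylide 10 (not isolated)
Conditions: potassium bis(trimethylsilyl)amide, THF, 0 °C; then 8, 0 °C → rt
Reagents that add atoms: none
Why: Wittig methoxymethylenation; the reactive non-stabilised ylide adds even to a neopentyl aldehyde, and the aldehyde cannot enolise under the basic conditions; the alkene geometry is irrelevant because the next step hydrolyses both isomers.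

Step 6
Reactants: 11 8-(2-methoxyethenyl)-8-(2-methylbut-3-en-2-yl)-1,4-dioxaspiro[4.5]decane
Product: 13 2-[8-(2-methylbut-3-en-2-yl)-1,4-dioxaspiro[4.5]decan-8-yl]acetaldehyde, via α-mercurio aldehyde 12 (not isolated)
Conditions: Hg(OAc)2 (1.1 equiv), THF/H2O (10:1), 0 °C; then sat. aq. KI
Reagents that add atoms: mercury diacetate, CC(=O)O[Hg]OC(C)=O (retained only in 12); water, O
Why: Enol ether hydrolysis by oxymercuration–demercuration; the electron-rich enol ether is mercurated far faster than the hindered vinyl group, water adds and methanol is lost, and iodide removes mercury from 12; the near-neutral medium spares the dioxolane, which aqueous acid strong enough to protonate this hindered enol ether would not reliably do.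

Step 7
Reactants: 13 2-[8-(2-methylbut-3-en-2-yl)-1,4-dioxaspiro[4.5]decan-8-yl]acetaldehyde
Product: 15 2-[8-(2-methylbut-3-en-2-yl)-1,4-dioxaspiro[4.5]decan-8-yl]prop-2-enal, via Mannich base 14 (not isolated)
Conditions: CH2=NMe2+ I−, Et3N, CH2Cl2, rt
Reagents that add atoms: dimethylmethyleneiminium iodide, C=[N+](C)C.[I-]
Why: Mannich aminomethylation of the only enolisable position followed by β-elimination of dimethylamine gives the α-methylene aldehyde; no ketone is present yet, so no competing enolisation or premature aldol can occur.

Step 8
Reactants: 15 2-[8-(2-methylbut-3-en-2-yl)-1,4-dioxaspiro[4.5]decan-8-yl]prop-2-enal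
Product: 16 2-[8-(2-methyl-3-oxobutan-2-yl)-1,4-dioxaspiro[4.5]decan-8-yl]prop-2-enal
Conditions: PdCl2 (10 mol %), CuCl, O2 (1 atm), DMF/H2O (7:1), rt
Reagents that add atoms: water, O
Why: Tsuji–Wacker oxidation; Markovnikov hydroxypalladation of the monosubstituted alkene gives the methyl ketone, while the electron-poor 1,1-disubstituted enal alkene binds divalent palladium poorly and is left; the reaction is run at room temperature so that the 1,5-diene 15 has no opportunity for a Cope shift.

Step 9
Reactants: 16 2-[8-(2-methyl-3-oxobutan-2-yl)-1,4-dioxaspiro[4.5]decan-8-yl]prop-2-enal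
Product: 18 (2R)-9,9-(ethylenedioxy)-2-hydroxy-5,5-dimethyl-1-methylidenespiro[5.5]undecan-4-one, via threonine enamine 17 (not isolated)
Conditions: O-tert-butyl-L-threonine (20 mol %), N-methylpyrrolidone, H2O (2 equiv), 4 °C → rt
Reagents that add atoms: O-tert-butyl-L-threonine, C[C@@H](OC(C)(C)C)[C@H](N)C(=O)O (retained only in 17)
Why: The primary amine condenses with the C4 methyl ketone and tautomerises to the secondary enamine 17, which can form only toward C3 because C5 is quaternary; its nucleophilic carbon adds to the aldehyde carbon C2, activated by a hydrogen bond from the carboxylic acid of the catalyst, and hydrolysis of the iminium releases 18 and the amino acid. The closest known reaction type is the amino-acid-catalysed enantioselective intramolecular enolexo aldol cyclisation of keto aldehydes and dialdehydes. Ring A closes in the 6-enolexo-exo-trig mode through a chair-like transition state in which the adjacent quaternary carbons C5 and C6 hold donor and acceptor together. The only new stereocentre, C2, is set by the catalyst: in the hydrogen-bonded transition state of an L-amino acid the enamine attacks the Re face of the aldehyde, which corresponds to the (2R) carbinol. The step needs 1,2- rather than 1,4-addition to the α-methylene aldehyde and attack on one enantiotopic face; the first should be favoured by acid-directed delivery to the carbonyl carbon under mild non-basic conditions at or below room temperature, and the second rests on the catalyst alone because ring B is still a symmetric ketal and the substrate is achiral. A primary amine is chosen because the tert-alkyl methyl ketone forms a secondary enamine without the allylic strain that would disfavour a proline-derived tertiary enamine.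

Step 10
Reactants: 18 (2R)-9,9-(ethylenedioxy)-2-hydroxy-5,5-dimethyl-1-methylidenespiro[5.5]undecan-4-one
Product: 19 (2R)-2-(tert-butyldimethylsilyloxy)-9,9-(ethylenedioxy)-5,5-dimethyl-1-methylidenespiro[5.5]undecan-4-one
Conditions: tBuMe2SiOTf, 2,6-lutidine, CH2Cl2, −78 °C
Reagents that add atoms: tert-butyldimethylsilyl trifluoromethanesulfonate, CC(C)(C)[Si](C)(C)OS(=O)(=O)C(F)(F)F
Why: Silylation with a silyl triflate and a hindered pyridine base is fast at −78 °C and too weakly basic to trigger retro-aldol or β-elimination of the β-hydroxy ketone; a silyl ether is chosen because a β-acyloxy ketone would eliminate to the dienone.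

Step 11
Reactants: 19 (2R)-2-(tert-butyldimethylsilyloxy)-9,9-(ethylenedioxy)-5,5-dimethyl-1-methylidenespiro[5.5]undecan-4-one
Product: 20 (2R,4S)-2-(tert-butyldimethylsilyloxy)-9,9-(ethylenedioxy)-5,5-dimethyl-1-methylidenespiro[5.5]undecan-4-ol
Conditions: (R)-2-methyl-CBS-oxazaborolidine (20 mol %), catecholborane, toluene, −78 → −40 °C; aq. NaOH work-up
Reagents that add atoms: none
Why: Corey–Bakshi–Shibata reduction under reagent control; the ketone lies between a quaternary carbon (large) and a methylene (small), the best case for catalyst discrimination, and the (R)-catalyst should give the (4S) carbinol cis to the C2 silyloxy group; both ring faces are comparably hindered (axial ring-B methylene on one, axial C5 methyl on the other), so substrate bias should be small, and catecholborane does not hydroborate the alkene at this temperature.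

Step 12
Reactants: 20 (2R,4S)-2-(tert-butyldimethylsilyloxy)-9,9-(ethylenedioxy)-5,5-dimethyl-1-methylidenespiro[5.5]undecan-4-ol
Product: 21 tert-butyl{[(2R,4R)-4-bromo-9,9-(ethylenedioxy)-5,5-dimethyl-1-methylidenespiro[5.5]undecan-2-yl]oxy}dimethylsilane
Conditions: PPh3, CBr4, toluene, 0 → 70 °C
Reagents that add atoms: tetrabromomethane, BrC(Br)(Br)Br
Why: Appel reaction; the alkoxyphosphonium ion is displaced by bromide with inversion to give the (4R) bromide trans to the C2 oxygen; in the diequatorial chair of 20 the leaving group has no antiperiplanar hydrogen, which disfavours E2, and phosphonium activation avoids a free cation that would undergo a Wagner–Meerwein shift.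

Step 13
Reactants: 21 tert-butyl{[(2R,4R)-4-bromo-9,9-(ethylenedioxy)-5,5-dimethyl-1-methylidenespiro[5.5]undecan-2-yl]oxy}dimethylsilane
Product: 22 (2R,4R)-4-bromo-2-(tert-butyldimethylsilyloxy)-5,5-dimethyl-1-methylidenespiro[5.5]undecan-9-one
Conditions: pyridinium p-toluenesulfonate, acetone/H2O (10:1), 55 °C
Reagents that add atoms: water, O
Why: Acid-catalysed ketal hydrolysis by exchange with acetone; the mild acid is tolerated by the secondary silyl ether, the alkyl bromide and the methylidene group.

Step 14
Reactants: 22 (2R,4R)-4-bromo-2-(tert-butyldimethylsilyloxy)-5,5-dimethyl-1-methylidenespiro[5.5]undecan-9-one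
Product: 23 (2R,4R,6S)-4-bromo-2-(tert-butyldimethylsilyloxy)-5,5-dimethyl-1-methylidene-9-(trimethylsilyloxy)spiro[5.5]undec-8-ene
Conditions: lithium bis[(R)-1-phenylethyl]amide, LiCl, Me3SiCl (in situ), THF, −100 °C
Reagents that add atoms: chlorotrimethylsilane, C[Si](C)(C)Cl
Why: Group-selective deprotonation by a chiral lithium amide with internal silyl quench, the known desymmetrisation of 4,4-disubstituted cyclohexanones; ring B sits in the chair with C5 equatorial and C1 axial, and the amide removes the axial α-hydrogen of the arm on the ring-A face of the C4 bromine, which defines C6 as S.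

Step 15
Reactants: 23 (2R,4R,6S)-4-bromo-2-(tert-butyldimethylsilyloxy)-5,5-dimethyl-1-methylidene-9-(trimethylsilyloxy)spiro[5.5]undec-8-ene
Product: 24 (2R,4R,6S,8S)-4,8-dibromo-2-(tert-butyldimethylsilyloxy)-5,5-dimethyl-1-methylidenespiro[5.5]undecan-9-one
Conditions: N-bromosuccinimide, NaHCO3, THF, −78 → 0 °C
Reagents that add atoms: N-bromosuccinimide, O=C1CCC(=O)N1Br
Why: Electrophilic bromination of a silyl enol ether, regiospecific at C8; bromine enters anti to the axial C1 substituent and gives the equatorial bromide cis to C5, which is also the thermodynamic epimer because an axial bromine would be 1,3-diaxial to C1.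

Step 16
Reactants: 24 (2R,4R,6S,8S)-4,8-dibromo-2-(tert-butyldimethylsilyloxy)-5,5-dimethyl-1-methylidenespiro[5.5]undecan-9-one
Product: 25 (2R,4R,6S,8S,9S)-4,8-dibromo-2-(tert-butyldimethylsilyloxy)-5,5,9-trimethyl-1-methylidenespiro[5.5]undecan-9-ol
Conditions: AlMe3 (3 equiv), toluene, −78 → 0 °C; aq. potassium sodium tartrate
Reagents that add atoms: trimethylaluminium, C[Al](C)C
Why: 1,2-Addition of excess trimethylaluminium, which with the carbonyl complexed by one aluminium delivers methyl along the axial trajectory, giving axial methyl and equatorial hydroxyl (9S, hydroxyl trans to the C8 bromine); the reagent is non-basic, so the α-bromo ketone is not enolised, and the diequatorial bromohydrin cannot close to an epoxide.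

Step 17
Reactants: 25 (2R,4R,6S,8S,9S)-4,8-dibromo-2-(tert-butyldimethylsilyloxy)-5,5,9-trimethyl-1-methylidenespiro[5.5]undecan-9-ol
Product: 26 tert-butyl{[(2R,4R,6S,8S,9S)-4,8-dibromo-9-chloro-5,5,9-trimethyl-1-methylidenespiro[5.5]undecan-2-yl]oxy}dimethylsilane
Conditions: 1-chloro-N,N,2-trimethylprop-1-en-1-amine, CH2Cl2, 0 °C → rt
Reagents that add atoms: 1-chloro-N,N,2-trimethylprop-1-en-1-amine, CC(C)=C(Cl)N(C)C
Why: Neutral deoxychlorination of a tertiary alcohol through its alkoxy-iminium chloride; ionisation gives an ion pair that returns chloride to the face the oxygen left, and bridging by the C8 bromine on the opposite face enforces the same outcome, so chloride ends trans to bromine with retention at C9 (9S); no free acid is present, so the allylic silyl ether and the methylidene group should survive.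

Step 18
Reactants: 26 tert-butyl{[(2R,4R,6S,8S,9S)-4,8-dibromo-9-chloro-5,5,9-trimethyl-1-methylidenespiro[5.5]undecan-2-yl]oxy}dimethylsilane
Product: 27 (2R,4R,6S,8S,9S)-4,8-dibromo-9-chloro-5,5,9-trimethyl-1-methylidenespiro[5.5]undecan-2-ol
Conditions: HF·pyridine, THF/pyridine, 0 °C → rt
Reagents that add atoms: none
Why: Fluoride-mediated desilylation under buffered, non-basic conditions, chosen so that neither secondary bromide nor the tertiary chloride is exposed to a base that could cause elimination.

## Compound list

1 | 1,4-dioxaspiro[4.5]decane-8-carboxylic acid | OC(=O)C1CCC2(CC1)OCCO2 | starting material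
2 | 3-methylbut-2-en-1-ol (prenol) | CC(C)=CCO | starting material
3 | 3-methylbut-2-en-1-yl 1,4-dioxaspiro[4.5]decane-8-carboxylate | CC(C)=CCOC(=O)C1CCC2(CC1)OCCO2 | intermediate
4 | 8-[(3-methylbut-2-en-1-yloxy)(trimethylsilyloxy)methylidene]-1,4-dioxaspiro[4.5]decane (silyl ketene acetal) | CC(C)=CCOC(O[Si](C)(C)C)=C1CCC2(CC1)OCCO2 | intermediate
5 | trimethylsilyl 8-(2-methylbut-3-en-2-yl)-1,4-dioxaspiro[4.5]decane-8-carboxylate | C=CC(C)(C)C1(C(=O)O[Si](C)(C)C)CCC2(CC1)OCCO2 | intermediate
6 | 8-(2-methylbut-3-en-2-yl)-1,4-dioxaspiro[4.5]decane-8-carboxylic acid | C=CC(C)(C)C1(C(=O)O)CCC2(CC1)OCCO2 | intermediate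
7 | [8-(2-methylbut-3-en-2-yl)-1,4-dioxaspiro[4.5]decan-8-yl]methanol | C=CC(C)(C)C1(CO)CCC2(CC1)OCCO2 | intermediate
8 | 8-(2-methylbut-3-en-2-yl)-1,4-dioxaspiro[4.5]decane-8-carbaldehyde | C=CC(C)(C)C1(C=O)CCC2(CC1)OCCO2 | intermediate
9 | (methoxymethyl)triphenylphosphonium chloride | COC[P+](c1ccccc1)(c1ccccc1)c1ccccc1.[Cl-] | starting material
10 | (methoxymethylidene)triphenylphosphorane | COC=P(c1ccccc1)(c1ccccc1)c1ccccc1 | intermediate
11 | 8-(2-methoxyethenyl)-8-(2-methylbut-3-en-2-yl)-1,4-dioxaspiro[4.5]decane (E/Z mixture) | COC=CC1(C(C)(C)C=C)CCC2(CC1)OCCO2 | intermediate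
12 | 2-(acetoxymercurio)-2-[8-(2-methylbut-3-en-2-yl)-1,4-dioxaspiro[4.5]decan-8-yl]acetaldehyde | CC(=O)O[Hg]C(C=O)C1(C(C)(C)C=C)CCC2(CC1)OCCO2 | intermediate
13 | 2-[8-(2-methylbut-3-en-2-yl)-1,4-dioxaspiro[4.5]decan-8-yl]acetaldehyde | O=CCC1(C(C)(C)C=C)CCC2(CC1)OCCO2 | intermediate
14 | 3-(dimethylamino)-2-[8-(2-methylbut-3-en-2-yl)-1,4-dioxaspiro[4.5]decan-8-yl]propanal (racemic Mannich base) | CN(C)CC(C=O)C1(C(C)(C)C=C)CCC2(CC1)OCCO2 | intermediate
15 | 2-[8-(2-methylbut-3-en-2-yl)-1,4-dioxaspiro[4.5]decan-8-yl]prop-2-enal | C=C(C=O)C1(C(C)(C)C=C)CCC2(CC1)OCCO2 | intermediate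
16 | 2-[8-(2-methyl-3-oxobutan-2-yl)-1,4-dioxaspiro[4.5]decan-8-yl]prop-2-enal | CC(=O)C(C)(C)C1(C(=C)C=O)CCC2(CC1)OCCO2 | intermediate
17 | (2S,3R)-3-tert-butoxy-2-({3-methyl-3-[8-(3-oxoprop-1-en-2-yl)-1,4-dioxaspiro[4.5]decan-8-yl]but-1-en-2-yl}amino)butanoic acid (enamine) | C=C(N[C@@H]([C@@H](C)OC(C)(C)C)C(=O)O)C(C)(C)C1(C(=C)C=O)CCC2(CC1)OCCO2 | intermediate
18 | (2R)-9,9-(ethylenedioxy)-2-hydroxy-5,5-dimethyl-1-methylidenespiro[5.5]undecan-4-one | C=C1[C@H](O)CC(=O)C(C)(C)C12CCC3(CC2)OCCO3 | intermediate
19 | (2R)-2-(tert-butyldimethylsilyloxy)-9,9-(ethylenedioxy)-5,5-dimethyl-1-methylidenespiro[5.5]undecan-4-one | C=C1[C@H](O[Si](C)(C)C(C)(C)C)CC(=O)C(C)(C)C12CCC3(CC2)OCCO3 | intermediate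
20 | (2R,4S)-2-(tert-butyldimethylsilyloxy)-9,9-(ethylenedioxy)-5,5-dimethyl-1-methylidenespiro[5.5]undecan-4-ol | C=C1[C@H](O[Si](C)(C)C(C)(C)C)C[C@H](O)C(C)(C)C12CCC3(CC2)OCCO3 | intermediate
21 | tert-butyl{[(2R,4R)-4-bromo-9,9-(ethylenedioxy)-5,5-dimethyl-1-methylidenespiro[5.5]undecan-2-yl]oxy}dimethylsilane | C=C1[C@H](O[Si](C)(C)C(C)(C)C)C[C@@H](Br)C(C)(C)C12CCC3(CC2)OCCO3 | intermediate
22 | (2R,4R)-4-bromo-2-(tert-butyldimethylsilyloxy)-5,5-dimethyl-1-methylidenespiro[5.5]undecan-9-one | C=C1[C@H](O[Si](C)(C)C(C)(C)C)C[C@@H](Br)C(C)(C)C12CCC(=O)CC2 | intermediate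
23 | (2R,4R,6S)-4-bromo-2-(tert-butyldimethylsilyloxy)-5,5-dimethyl-1-methylidene-9-(trimethylsilyloxy)spiro[5.5]undec-8-ene | C=C1[C@H](O[Si](C)(C)C(C)(C)C)C[C@@H](Br)C(C)(C)[C@]12CCC(O[Si](C)(C)C)=CC2 | intermediate
24 | (2R,4R,6S,8S)-4,8-dibromo-2-(tert-butyldimethylsilyloxy)-5,5-dimethyl-1-methylidenespiro[5.5]undecan-9-one | C=C1[C@H](O[Si](C)(C)C(C)(C)C)C[C@@H](Br)C(C)(C)[C@]12CCC(=O)[C@@H](Br)C2 | intermediate
25 | (2R,4R,6S,8S,9S)-4,8-dibromo-2-(tert-butyldimethylsilyloxy)-5,5,9-trimethyl-1-methylidenespiro[5.5]undecan-9-ol | C=C1[C@H](O[Si](C)(C)C(C)(C)C)C[C@@H](Br)C(C)(C)[C@]12CC[C@](C)(O)[C@@H](Br)C2 | intermediate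
26 | tert-butyl{[(2R,4R,6S,8S,9S)-4,8-dibromo-9-chloro-5,5,9-trimethyl-1-methylidenespiro[5.5]undecan-2-yl]oxy}dimethylsilane | C=C1[C@H](O[Si](C)(C)C(C)(C)C)C[C@@H](Br)C(C)(C)[C@]12CC[C@](C)(Cl)[C@@H](Br)C2 | intermediate
27 | (2R,4R,6S,8S,9S)-4,8-dibromo-9-chloro-5,5,9-trimethyl-1-methylidenespiro[5.5]undecan-2-ol | C=C1[C@H](O)C[C@@H](Br)C(C)(C)[C@]12CC[C@](C)(Cl)[C@@H](Br)C2 | target

Total step count: 18. Longest linear sequence: 18 steps (from 1).

## Least certain steps

**Step 9 (key step).**
- What may go wrong:
  - conjugate addition of the enamine to the methylidene terminus (a competing six-membered closure) instead of 1,2-addition;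
  - dehydration of the aldol to the cross-conjugated dienone, or retro-aldol on prolonged exposure;
  - slow enamine formation at the hindered ketone while the aldehyde ties up the catalyst as an imine;
  - fragmentation of the enamine, which is formally a strained 1,5-diene, by a [3,3] shift if heated;
  - insufficient facial discrimination.
- Fallback (from 16, back at 18): 16 is cyclised with lithium diisopropylamide in THF at −78 °C and quenched cold. Only the methyl ketone can be deprotonated, and a lithium enolate adds 1,2 to an enal at this temperature. This gives racemic 9,9-(ethylenedioxy)-2-hydroxy-5,5-dimethyl-1-methylidenespiro[5.5]undecan-4-one F1. A Sharpless kinetic resolution of this secondary allylic alcohol (Ti(OiPr)4, L-(+)-diisopropyl tartrate, tBuOOH 0.6 equiv, 4 Å sieves, CH2Cl2, −20 °C) should consume the (S)-enantiomer as the spiro-epoxy alcohol (1S,2S)-9,9-(ethylenedioxy)-2-hydroxy-5,5-dimethylspiro[5.5]undecan-4-one-1-spiro-2′-oxirane F2 and leave (R)-alcohol 18.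

**Step 12.**
- What may go wrong: backside attack at the neopentyl carbon C4 is slow because the incoming bromide passes syn-axial to a ring-B methylene. The phosphonium intermediate may instead eliminate through the ring-flipped conformer, or ionise with 1,2-shift of the C5–C6 bond (ring contraction).
- Fallback (from 19, back at 22): this replaces backside by frontside displacement.
  - 19 is reduced with the enantiomeric (S)-2-methyl-CBS-oxazaborolidine and catecholborane to the trans carbinol (2R,4R)-2-(tert-butyldimethylsilyloxy)-9,9-(ethylenedioxy)-5,5-dimethyl-1-methylidenespiro[5.5]undecan-4-ol F3.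
  - Quinoline-8-sulfonyl chloride, pyridine and DMAP give its quinoline-8-sulfonate F4.
  - Pyridinium p-toluenesulfonate in wet acetone removes the ketal to give (2R,4R)-2-(tert-butyldimethylsilyloxy)-5,5-dimethyl-1-methylidene-9-oxospiro[5.5]undecan-4-yl quinoline-8-sulfonate F5.
  - TiBr4 in CH2Cl2 at −78 °C, chelated by the sulfonate and the quinoline nitrogen, delivers bromide to the face from which the leaving group departs (retention), giving 22.

**Step 11.**
- What may go wrong: the catalyst has to override whatever facial bias the ring has. If the pairing is mismatched, the reduction of this hindered ketone may be slow and give the trans carbinol as well.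
- Fallback (from 19, back at 20): thermodynamic control instead of reagent control. Dissolving-metal reduction (Li, liquid NH3, tBuOH, THF, −78 °C) should give the more stable equatorial carbinol, which is 20; the axial epimer would be syn-axial to a ring-B methylene. No new compound is involved.

**Step 14.**
- What may go wrong: the chiral amide may not discriminate well between the two arms, since the existing ring-A centres can be matched or mismatched with it. The result would be a mixture of regioisomeric enol ethers and hence of C6 epimers.
- Fallback (from 22, back at 24): separation and recycling instead of reagent control.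
  - Lithium diisopropylamide/Me3SiCl gives 23 together with its regioisomer (2R,4R,6R)-4-bromo-2-(tert-butyldimethylsilyloxy)-5,5-dimethyl-1-methylidene-9-(trimethylsilyloxy)spiro[5.5]undec-8-ene F6.
  - Bromination of the mixture as in step 15 gives 24 and (2R,4R,6R,8R)-4,8-dibromo-2-(tert-butyldimethylsilyloxy)-5,5-dimethyl-1-methylidenespiro[5.5]undecan-9-one F7. These are diastereomers and separable by chromatography.
  - F7 is returned to 22 by zinc in acetic acid, which removes only the α-keto bromine.

**Step 17.**
- What may go wrong: ionisation at C9 may end in loss of a proton (alkene formation), or chloride may capture an open cation from the axial face and give the C9 epimer with bromine and chlorine cis.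
- Fallback (from 23, back at 26): alkene dihalogenation instead of alcohol substitution.
  - MeLi cleaves the enol silane to the lithium enolate, and PhNTf2 gives (2R,4R,6S)-4-bromo-2-(tert-butyldimethylsilyloxy)-5,5-dimethyl-1-methylidenespiro[5.5]undec-8-en-9-yl trifluoromethanesulfonate F8.
  - Negishi coupling (MeZnCl, Pd(PPh3)4, THF) gives (2R,4R,6S)-4-bromo-2-(tert-butyldimethylsilyloxy)-5,5,9-trimethyl-1-methylidenespiro[5.5]undec-8-ene F9.
  - Tetrabutylammonium dichlorobromate (CH2Cl2, −78 °C) adds bromine and chlorine anti across the more electron-rich trisubstituted alkene, with chloride at the tertiary carbon and bromine on the face away from the axial C1 substituent, to give 26.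

## Further compounds

F1 | step 9 | racemic 9,9-(ethylenedioxy)-2-hydroxy-5,5-dimethyl-1-methylidenespiro[5.5]undecan-4-one | C=C1C(O)CC(=O)C(C)(C)C12CCC3(CC2)OCCO3
F2 | step 9 | (1S,2S)-9,9-(ethylenedioxy)-2-hydroxy-5,5-dimethylspiro[5.5]undecan-4-one-1-spiro-2′-oxirane | C1O[C@]12[C@@H](O)CC(=O)C(C)(C)C23CCC4(CC3)OCCO4
F3 | step 12 | (2R,4R)-2-(tert-butyldimethylsilyloxy)-9,9-(ethylenedioxy)-5,5-dimethyl-1-methylidenespiro[5.5]undecan-4-ol | C=C1[C@H](O[Si](C)(C)C(C)(C)C)C[C@@H](O)C(C)(C)C12CCC3(CC2)OCCO3
F4 | step 12 | (2R,4R)-2-(tert-butyldimethylsilyloxy)-9,9-(ethylenedioxy)-5,5-dimethyl-1-methylidenespiro[5.5]undecan-4-yl quinoline-8-sulfonate | C=C1[C@H](O[Si](C)(C)C(C)(C)C)C[C@@H](OS(=O)(=O)c2cccc3cccnc23)C(C)(C)C12CCC3(CC2)OCCO3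
F5 | step 12 | (2R,4R)-2-(tert-butyldimethylsilyloxy)-5,5-dimethyl-1-methylidene-9-oxospiro[5.5]undecan-4-yl quinoline-8-sulfonate | C=C1[C@H](O[Si](C)(C)C(C)(C)C)C[C@@H](OS(=O)(=O)c2cccc3cccnc23)C(C)(C)C12CCC(=O)CC2
F0 | step 11 | none | none
F6 | step 14 | (2R,4R,6R)-4-bromo-2-(tert-butyldimethylsilyloxy)-5,5-dimethyl-1-methylidene-9-(trimethylsilyloxy)spiro[5.5]undec-8-ene | C=C1[C@H](O[Si](C)(C)C(C)(C)C)C[C@@H](Br)C(C)(C)[C@]12CC=C(O[Si](C)(C)C)CC2
F7 | step 14 | (2R,4R,6R,8R)-4,8-dibromo-2-(tert-butyldimethylsilyloxy)-5,5-dimethyl-1-methylidenespiro[5.5]undecan-9-one | C=C1[C@H](O[Si](C)(C)C(C)(C)C)C[C@@H](Br)C(C)(C)[C@]12C[C@@H](Br)C(=O)CC2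
F8 | step 17 | (2R,4R,6S)-4-bromo-2-(tert-butyldimethylsilyloxy)-5,5-dimethyl-1-methylidenespiro[5.5]undec-8-en-9-yl trifluoromethanesulfonate | C=C1[C@H](O[Si](C)(C)C(C)(C)C)C[C@@H](Br)C(C)(C)[C@]12CCC(OS(=O)(=O)C(F)(F)F)=CC2
F9 | step 17 | (2R,4R,6S)-4-bromo-2-(tert-butyldimethylsilyloxy)-5,5,9-trimethyl-1-methylidenespiro[5.5]undec-8-ene | C=C1[C@H](O[Si](C)(C)C(C)(C)C)C[C@@H](Br)C(C)(C)[C@]12CCC(C)=CC2
A1 | alternative 1 | 4-[(3S,5R)-3,5-bis(tert-butyldimethylsilyloxy)-2-methylhept-6-yn-2-yl]phenol | C#C[C@H](O[Si](C)(C)C(C)(C)C)C[C@H](O[Si](C)(C)C(C)(C)C)C(C)(C)c1ccc(O)cc1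
A2 | alternative 1 | (2R,4S)-2,4-bis(tert-butyldimethylsilyloxy)-5,5-dimethyl-1-methylidenespiro[5.5]undeca-7,10-dien-9-one | C=C1[C@H](O[Si](C)(C)C(C)(C)C)C[C@H](O[Si](C)(C)C(C)(C)C)C(C)(C)C12C=CC(=O)C=C2
A3 | alternative 2 | (E)-γ-bisabolene | CC1=CC/C(=C(\C)CCC=C(C)C)CC1
A4 | alternative 2 | (4R,6S)-4-bromo-5,5,9-trimethyl-1-methylidenespiro[5.5]undec-8-ene | C=C1CC[C@@H](Br)C(C)(C)[C@]12CCC(C)=CC2
A5 | alternative 3 | (3R)-3-bromo-2,2-dimethyl-6-oxocyclohexane-1-carbaldehyde | O=C1CC[C@@H](Br)C(C)(C)C1C=O
A6 | alternative 3 | but-3-en-2-one | C=CC(C)=O
A7 | alternative 3 | (4R,6R)-4-bromo-5,5-dimethylspiro[5.5]undec-7-ene-1,9-dione | O=C1CC[C@@H](Br)C(C)(C)[C@]12CCC(=O)C=C2
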